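**Plan**
- Retrosynthesis: cut C4=C5 of the 3,6-dihydro-1,2-dioxine (ring-closing metathesis). Then cut the ketal bond C6–O1 (hydroperoxide plus 1-alkyl-1-methoxyallene), C6–C1' (allene alkylation) and C12'–C13' (Grignard reagent plus sorbyl acetate). The hydroperoxide is cut at C3–O2 (oxa-Michael addition to penta-2,4-dienal).
- Enabling feature: the ring is a bis-allylic peroxide. C4=C5 is the only ring bond that touches neither an oxygen nor a stereocentre, and it lies between C3 (on O2) and C6 (on O1). Opening it leaves two vinyl groups on an acyclic mixed peroxyketal, and a vinyl group on a C(OMe)(OOR) carbon is what H+/ROOH addition to a methoxyallene creates.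
- Forward: the side chain (steps 1–5) and the hydroperoxide (steps 6–9) are made separately. They are joined, and the only ring is closed, in one final flask (step 10). No helper group remains, and the base-sensitive dioxine meets no further reagent.
- Stereochemistry: C3 (R) comes from enantioselective iminium-catalysed peroxidation. C6 (R) comes from peroxyketalisation under chiral phosphoric acid control and is kept because the ring is closed at carbon under neutral conditions. The 14'E,16'E diene is bought with sorbyl acetate, and the ring olefin is Z by ring size.

Key step: step 10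

Assumption: precedent does not give the sense of induction of the chiral phosphoric acid at C6, so the acid enantiomer is chosen to deliver 6R; compounds 3, 8 and 13 are taken as purchasable.

Step 1
Reactants: 1 12-bromododecan-1-ol
Product: 2 2-[(12-bromododecyl)oxy]oxane
Conditions: 3,4-dihydro-2H-pyran, pyridinium p-toluenesulfonate (5 mol %), CH2Cl2, rt
Reagents that add atoms: 3,4-dihydro-2H-pyran, C1=COCCC1
Why: Acid-catalysed addition of the alcohol to the enol ether (tetrahydropyranyl protection) removes the acidic OH so that the bromide can be turned into a Grignard reagent; the acetal carbon forms as a racemate and leaves again in step 3.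

Step 2
Reactants: 2 2-[(12-bromododecyl)oxy]oxane; 3 (2E,4E)-hexa-2,4-dien-1-yl acetate (sorbyl acetate)
Product: 5 2-{[(14E,16E)-octadeca-14,16-dien-1-yl]oxy}oxane, via Grignard reagent 4 (not isolated)
Conditions: Mg, THF, 40 °C; then 3, Li2CuCl4 (3 mol %), THF, −10 °C
Reagents that add atoms: magnesium, [Mg] (stays in intermediate 4 only)
Why: Kochi-type copper-catalysed cross-coupling of a primary alkyl Grignard reagent with an allylic acetate, which with sorbyl acetate is known to substitute at the acetate-bearing carbon and to keep the E,E geometry, so both side-chain double bonds are bought with 3.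

Step 3
Reactants: 5 2-{[(14E,16E)-octadeca-14,16-dien-1-yl]oxy}oxane
Product: 6 (14E,16E)-octadeca-14,16-dien-1-ol
Conditions: p-toluenesulfonic acid monohydrate (5 mol %), MeOH, rt
Reagents that add atoms: none
Why: Acid-catalysed transacetalisation to methanol frees the primary alcohol under conditions that leave the remote E,E-diene untouched.

Step 4
Reactants: 6 (14E,16E)-octadeca-14,16-dien-1-ol
Product: 7 (2E,4E)-18-iodooctadeca-2,4-diene
Conditions: PPh3, imidazole, I2, CH2Cl2, 0 °C, dark
Reagents that add atoms: iodine, [I][I]
Why: Appel-type iodination, an SN2 displacement of the alkoxyphosphonium ion by iodide under nearly neutral conditions, gives the primary iodide needed for a clean alkylation in step 5.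

Step 5
Reactants: 7 (2E,4E)-18-iodooctadeca-2,4-diene; 8 methoxyallene (1-methoxypropa-1,2-diene)
Product: 10 (17E,19E)-3-methoxyhenicosa-1,2,17,19-tetraene, via 1-lithio-1-methoxyallene 9 (not isolated)
Conditions: 8 (1.5 equiv), n-BuLi, THF, −40 °C; then 7, −78 °C to rt; NaHCO3 work-up, Et3N-deactivated silica
Reagents that add atoms: n-butyllithium, [Li]CCCC (lithium stays in intermediate 9 only)
Why: Methoxyallene is deprotonated selectively at the oxygen-bearing carbon and the lithioallene is alkylated there by primary iodides (SN2), a standard route to 1-alkyl-1-methoxyallenes, which are masked vinyl ketones at the oxidation level of ketal carbon C6.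

Step 6
Reactants: 11 2,3-dimethylbut-2-ene
Product: 12 2-methoxypropan-2-yl hydroperoxide
Conditions: O3, CH2Cl2/MeOH, −78 °C; no reductive work-up
Reagents that add atoms: ozone, [O-][O+]=O; methanol, CO
Why: Criegee ozonolysis in a participating solvent, in which one half of the symmetrical alkene leaves as acetone and the other half is trapped by methanol as the alpha-methoxy hydroperoxide, a mono-protected form of H2O2.

Step 7
Reactants: 12 2-methoxypropan-2-yl hydroperoxide; 13 (2E)-penta-2,4-dienal
Product: 14 (3R)-3-[(2-methoxypropan-2-yl)peroxy]pent-4-enal
Conditions: 12 (1.5 equiv), (R)-2-{bis[3,5-bis(trifluoromethyl)phenyl][(trimethylsilyl)oxy]methyl}pyrrolidine (10 mol %), toluene, −10 °C; used crude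
Reagents that add atoms: none
Why: Enantioselective iminium-catalysed oxa-Michael addition of a hydroperoxide to an enal (organocatalytic peroxidation of enals), in which the diaryl(silyloxy)methyl group of the (R)-catalyst covers one face of the E, s-trans iminium ion so that oxygen attacks C3 from the open face and sets 3R, while attack at C3 should outrun attack at C5 because C3 lies closer to the iminium charge and the low temperature keeps the addition under kinetic control.

Step 8
Reactants: 14 (3R)-3-[(2-methoxypropan-2-yl)peroxy]pent-4-enal
Product: 15 (3R)-3-[(2-methoxypropan-2-yl)peroxy]pent-4-enoic acid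
Conditions: NaClO2, NaH2PO4, 2-methylbut-2-ene, t-BuOH/H2O, 0 °C
Reagents that add atoms: sodium chlorite, [Na+].[O-]Cl=O
Why: Pinnick oxidation converts the sensitive beta-peroxy aldehyde into the acid at about pH 4 without touching the O–O bond, the vinyl group (hypochlorous acid is intercepted by 2-methylbut-2-ene) or the C3 centre.

Step 9
Reactants: 15 (3R)-3-[(2-methoxypropan-2-yl)peroxy]pent-4-enoic acid
Product: 16 methyl (3R)-3-hydroperoxypent-4-enoate
Conditions: p-toluenesulfonic acid monohydrate (10 mol %), MeOH, rt
Reagents that add atoms: methanol, CO
Why: Fischer esterification and acid-catalysed methanolysis of the 2-methoxyprop-2-yl perketal run side by side with one catalyst in methanol, which forms the methyl ester and frees the hydroperoxide without breaking any bond to C3.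

Step 10
Reactants: 10 (17E,19E)-3-methoxyhenicosa-1,2,17,19-tetraene; 16 methyl (3R)-3-hydroperoxypent-4-enoate
Product: 18 xestin A, methyl 2-[(3R,6R)-6-methoxy-6-[(14E,16E)-octadeca-14,16-dien-1-yl]-3,6-dihydro-1,2-dioxin-3-yl]acetate, via acyclic peroxyketal 17 (not isolated)
Conditions: a) 16 (1.1 equiv), 3,3'-bis(2,4,6-triisopropylphenyl)-1,1'-binaphthyl-2,2'-diyl hydrogen phosphate (5 mol %, the enantiomer that gives 17), 4 Å molecular sieves, toluene, −40 °C; then 2,6-di-tert-butyl-4-methylpyridine (10 mol %), cold filtration through neutral alumina; b) RuCl2(PCy3)2(=CHPh) (first-generation Grubbs catalyst, 10 mol %), CH2Cl2 (2 mM), 35 °C, argon sparge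
Reagents that add atoms: none
Why: Proposed new method: the chiral phosphoric acid protonates the central allene carbon of 10 while its P=O oxygen binds the OOH proton of 16, so the peroxide oxygen is delivered within a contact ion pair to the methoxy-bearing carbon of the nascent 1-methoxyallyl cation, which creates the mixed peroxyketal and its vinyl group in one atom-economical addition (17); once the acid is removed, the ruthenium benzylidene loads onto the less hindered vinyl group at C3 and closes C4=C5 by [2+2] cycloaddition and cycloreversion on the ketal-bound vinyl group with loss of ethene. The closest known reaction types are the acid-catalysed addition of hydroperoxides to enol ethers, chiral-phosphoric-acid-catalysed additions of hydroperoxides to imines and of alcohols to enol ethers, hydroalkoxylation of alkoxyallenes followed by ring-closing metathesis to unsaturated cyclic acetals, and olefin metathesis of substrates that hold a dialkyl peroxide; new are the pairing of a hydroperoxide with an alkoxyallene and catalyst control over an acyclic peroxyketal carbon. The one ring formed, the six-membered 1,2-dioxine, is closed by ring-closing metathesis, and its size allows only the Z olefin. The one new stereocentre, C6, is set under kinetic control by the 3,3'-aryl pocket of the phosphate, which has to tell the methoxy group from the alkyl chain on the two sides of the enol-ether face, reinforced by the neighbouring C3 centre of 16, while C3 itself is carried through unchanged. Because the ring is then closed at carbon under neutral conditions, neither C6–O bond is ionised again, so the ketal configuration, which would equilibrate in any acid-mediated closure at oxygen, is kept. The selectivities needed are alpha over gamma attack on the cation, secured by the charge on the oxygen-bearing carbon, and metathesis of the two monosubstituted vinyl groups only, secured by the 1,4-disubstituted and conjugated nature of the side-chain diene, to which the first-generation catalyst is nearly blind, by the fast six-ring closure, and by the inertness of the dialkyl peroxide towards the ruthenium alkylidene.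

**Compound list**
1 | 12-bromododecan-1-ol | OCCCCCCCCCCCCBr | starting material
2 | 2-[(12-bromododecyl)oxy]oxane | BrCCCCCCCCCCCCOC1CCCCO1 | intermediate
3 | (2E,4E)-hexa-2,4-dien-1-yl acetate (sorbyl acetate) | C/C=C/C=C/COC(C)=O | starting material
4 | {12-[(oxan-2-yl)oxy]dodecyl}magnesium bromide | Br[Mg]CCCCCCCCCCCCOC1CCCCO1 | intermediate
5 | 2-{[(14E,16E)-octadeca-14,16-dien-1-yl]oxy}oxane | C/C=C/C=C/CCCCCCCCCCCCCOC1CCCCO1 | intermediate
6 | (14E,16E)-octadeca-14,16-dien-1-ol | C/C=C/C=C/CCCCCCCCCCCCCO | intermediate
7 | (2E,4E)-18-iodooctadeca-2,4-diene | C/C=C/C=C/CCCCCCCCCCCCCI | intermediate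
8 | methoxyallene (1-methoxypropa-1,2-diene) | COC=C=C | starting material
9 | 1-lithio-1-methoxyallene | [Li]C(OC)=C=C | intermediate
10 | (17E,19E)-3-methoxyhenicosa-1,2,17,19-tetraene | C/C=C/C=C/CCCCCCCCCCCCCC(OC)=C=C | intermediate
11 | 2,3-dimethylbut-2-ene | CC(C)=C(C)C | starting material
12 | 2-methoxypropan-2-yl hydroperoxide | COC(C)(C)OO | intermediate
13 | (2E)-penta-2,4-dienal | C=C/C=C/C=O | starting material
14 | (3R)-3-[(2-methoxypropan-2-yl)peroxy]pent-4-enal | C=C[C@@H](CC=O)OOC(C)(C)OC | intermediate
15 | (3R)-3-[(2-methoxypropan-2-yl)peroxy]pent-4-enoic acid | C=C[C@@H](CC(=O)O)OOC(C)(C)OC | intermediate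
16 | methyl (3R)-3-hydroperoxypent-4-enoate | C=C[C@@H](CC(=O)OC)OO | intermediate
17 | methyl (3R)-3-{[(3R,17E,19E)-3-methoxyhenicosa-1,17,19-trien-3-yl]peroxy}pent-4-enoate | C/C=C/C=C/CCCCCCCCCCCCC[C@](OC)(C=C)OO[C@@H](C=C)CC(=O)OC | intermediate
18 | xestin A, methyl 2-[(3R,6R)-6-methoxy-6-[(14E,16E)-octadeca-14,16-dien-1-yl]-3,6-dihydro-1,2-dioxin-3-yl]acetate | C/C=C/C=C/CCCCCCCCCCCCC[C@]1(OC)C=C[C@@H](CC(=O)OC)OO1 | target

Total step count: 10. Longest linear sequence: 6 steps (steps 1, 2, 3, 4, 5 and 10).

**Steps most likely to fail**

Step 10 (labelled step).
- What may go wrong: weak facial discrimination at the ketal carbon inside the ion pair, erosion of the C6 configuration by re-ionisation before the acid is removed, and, to a lesser degree, slow engagement of the side-chain diene by ruthenium.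
- Fallback: it sets out from 10 and 16 and gives up catalyst control in favour of separation and thermodynamic recycling, all by known chemistry.
  - Pyridinium p-toluenesulfonate in CH2Cl2 at 0 °C adds 16 to 10 without facial bias. This should give 17 together with its ketal epimer methyl (3R)-3-{[(3S,17E,19E)-3-methoxyhenicosa-1,17,19-trien-3-yl]peroxy}pent-4-enoate F1.
  - The mixture is isolated on triethylamine-deactivated silica and cyclised with RuCl2(PCy3)2(=CHPh). This should give 18 and its C6 epimer methyl 2-[(3R,6S)-6-methoxy-6-[(14E,16E)-octadeca-14,16-dien-1-yl]-3,6-dihydro-1,2-dioxin-3-yl]acetate F2.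
  - The two cyclic ketals are separated by chromatography.
  - F2 is returned to the pool by equilibration with p-toluenesulfonic acid in methanol through the cyclic peroxycarbenium ion, followed by renewed separation.
  - The fallback comes back to the route at 18.

Step 7.
- What may go wrong: addition of the hydroperoxide at the unsubstituted terminus C5 (1,6-addition), collapse of the enamine onto the O–O bond with epoxide formation, and polymerisation of the dienal.
- Fallback: it sets out from 12 and blocks the diene terminus, which also changes the metathesis partner.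
  - Purchased (2E,4E)-hexa-2,4-dienal F3 is peroxidised with 12 and the same (R)-catalyst to (3R,4E)-3-[(2-methoxypropan-2-yl)peroxy]hex-4-enal F4.
  - Pinnick oxidation should give (3R,4E)-3-[(2-methoxypropan-2-yl)peroxy]hex-4-enoic acid F5.
  - Acidic methanol should give methyl (3R,4E)-3-hydroperoxyhex-4-enoate F6.
  - Acid-catalysed addition of F6 to 10 should give methyl (3R,4E)-3-{[(3R,17E,19E)-3-methoxyhenicosa-1,17,19-trien-3-yl]peroxy}hex-4-enoate F7.
  - Here ruthenium has to start at the hindered ketal-bound vinyl group. RuCl2(PCy3)(H2IMes)(=CHPh) (second-generation Grubbs catalyst) is therefore used, and the ring closes onto the propenyl group with loss of propene.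
  - The fallback comes back to the route at 18.

Step 9.
- What may go wrong: acid-induced Hock-type fragmentation of the free allylic hydroperoxide during the slow esterification, and losses on handling a small, oxygen-rich hydroperoxide.
- Fallback: it sets out from 15 and never isolates the hydroperoxide.
  - Trimethylsilyldiazomethane in toluene/MeOH esterifies 15 under neutral conditions to methyl (3R)-3-[(2-methoxypropan-2-yl)peroxy]pent-4-enoate F8.
  - F8, 10 and one equivalent of methanol are then treated with the acid catalyst of step 10. The hydroperoxide is released by perketal exchange and is captured at once and irreversibly by the allene.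
  - The fallback comes back to the route at 17, which is cyclised as in step 10.

**Further compounds**
F1 | step 10 | methyl (3R)-3-{[(3S,17E,19E)-3-methoxyhenicosa-1,17,19-trien-3-yl]peroxy}pent-4-enoate | C/C=C/C=C/CCCCCCCCCCCCC[C@@](OC)(C=C)OO[C@@H](C=C)CC(=O)OC
F2 | step 10 | methyl 2-[(3R,6S)-6-methoxy-6-[(14E,16E)-octadeca-14,16-dien-1-yl]-3,6-dihydro-1,2-dioxin-3-yl]acetate | C/C=C/C=C/CCCCCCCCCCCCC[C@@]1(OC)C=C[C@@H](CC(=O)OC)OO1
F3 | step 7 | (2E,4E)-hexa-2,4-dienal | C/C=C/C=C/C=O
F4 | step 7 | (3R,4E)-3-[(2-methoxypropan-2-yl)peroxy]hex-4-enal | C/C=C/[C@@H](CC=O)OOC(C)(C)OC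
F5 | step 7 | (3R,4E)-3-[(2-methoxypropan-2-yl)peroxy]hex-4-enoic acid | C/C=C/[C@@H](CC(=O)O)OOC(C)(C)OC
F6 | step 7 | methyl (3R,4E)-3-hydroperoxyhex-4-enoate | C/C=C/[C@@H](CC(=O)OC)OO
F7 | step 7 | methyl (3R,4E)-3-{[(3R,17E,19E)-3-methoxyhenicosa-1,17,19-trien-3-yl]peroxy}hex-4-enoate | C/C=C/C=C/CCCCCCCCCCCCC[C@](OC)(C=C)OO[C@@H](/C=C/C)CC(=O)OC
F8 | step 9 | methyl (3R)-3-[(2-methoxypropan-2-yl)peroxy]pent-4-enoate | C=C[C@@H](CC(=O)OC)OOC(C)(C)OC
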